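**Plan**
- Retrosynthetic cuts, in order: the cyclobutane bonds C8–C8′ and C9–C9′ (two identical enol-lactone halves); the butenolide at O–C12 and C7=C11; C4=C15; the cyclopropane bond C1–C3; last the ring-fusion bond C5–C10.
- Enabling feature: in each half, rings A and B share only C5–C10. Without that bond and C1–C3, carbons C1–C10 form one ten-membered ring carrying C14 on C10, C15 on C4, oxygen on C8 and an alkylidene on C7, which is the ring of germacrone.
- Forward ring order: ten-membered ring → rings A and B together by transannular C5–C10 closure of the 1,10-epoxide → cyclopropane (C1–C3, ring A contracting to a cyclopentane) → butenolide on C7/C8 → cyclobutane by photodimerisation.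
- Stereochemistry: C1 and C10 from a catalyst-controlled epoxidation; C10 (inversion) and C5 (trans fusion) from the transannular step; C1 (second inversion) and C3 from the enolate displacement; C8, C9, C8′, C9′ from the α-face, head-to-head, anti photodimerisation of one enantiomer.

Key step: step 2

Assumption: the D-fructose-derived Shi ketone is taken to deliver oxygen to the face of C1=C10 that gives the (1R,10R)-epoxide, by analogy with acyclic (E)-trisubstituted alkenes; if the sense is opposite, the enantiomeric ketone is used.

Numbering: eudesmane numbering throughout (C14 on C10, C15 on C4); "lindenane" means the eudesmane skeleton with an added C1–C3 bond.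

Step 1
Reactants: 1 germacrone ((1(10)E,4E)-germacra-1(10),4,7(11)-trien-8-one)
Product: 2 (1R,10R)-1,10-epoxygermacra-4,7(11)-dien-8-one (trans-epoxide, 4E alkene kept)
Conditions: D-fructose-derived Shi ketone (0.3 equiv), KHSO5 (as Oxone), K2CO3, Bu4NHSO4, MeCN–CH2(OMe)2 / aq. Na2B4O7–Na2EDTA buffer, −10 → 0 °C; chromatography
Reagents that add atoms: potassium peroxymonosulfate (KHSO5, active part of Oxone), [K+].[O-]S(=O)(=O)OO
Why: Shi asymmetric epoxidation, in which the chiral dioxirane formed in situ transfers oxygen through a spiro transition state to the electron-rich (E)-trisubstituted C1=C10 alkene, whose single exposed face in each ring conformer makes the catalyst's choice of conformer the source of both new stereocenters (1R,10R), while the C7=C11 alkene is deactivated by conjugation with the C8 carbonyl and the regioisomeric 4,5-epoxide is removed by chromatography.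

Step 2
Reactants: 2 (1R,10R)-1,10-epoxygermacra-4,7(11)-dien-8-one
Product: 3 (1R,5S,10R)-1-hydroxyeudesma-4(15),7(11)-dien-8-one (1β-OH, 5α-H, 10β-CH3)
Conditions: BF3·OEt2 (1 equiv), toluene, −40 → 0 °C; aq. NaHCO3; AgNO3–SiO2 chromatography
Reagents that add atoms: none
Why: BF3 binds the epoxide oxygen, the tertiary C10–O bond ionises, and the C4=C5 π bond attacks C10 across the ring from the side opposite the departing oxygen, after which the C4 cation loses a proton from C15 to leave the exocyclic alkene. The closest known reaction type is the Lewis-acid-promoted transannular cyclisation of germacra-1(10),4-diene 1,10-epoxides to 1-hydroxyeudesmanes, a cation–olefin cyclisation ended by elimination. The one new bond, C5–C10, divides the ten-membered ring into two six-membered rings: ring A closes in the 6-endo mode toward both the alkene and the epoxide (C4 and C1 stay inside it), ring B in the 6-exo mode (C4 and C1 lie outside it). C10 is set by inversion at the epoxide carbon and C5 by the crossed chair–chair conformer of the (E,E)-diene, which puts H5 anti to C14 across the new bond (trans fusion), while C1 keeps its oxygen and its configuration from 2 (1β-OH, equatorial). The step needs the C4=C5 alkene to react and the C7=C11 alkene to stay out, which its conjugation with the C8 carbonyl secures, and it needs proton loss from C15 instead of C3, which is favoured by a short exposure at low temperature and checked by removing endocyclic isomers on AgNO3-impregnated silica. A Lewis acid in a non-basic medium is used because the epoxide is β,γ to the C8 ketone and base would open it by elimination toward C9.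

Step 3
Reactants: 3 (1R,5S,10R)-1-hydroxyeudesma-4(15),7(11)-dien-8-one; 4 p-toluenesulfonyl chloride
Product: 5 1β-tosyloxyeudesma-4(15),7(11)-dien-8-one
Conditions: TsCl, pyridine, DMAP (cat.), CH2Cl2, 0 °C → rt
Reagents that add atoms: p-toluenesulfonyl chloride (4), Cc1ccc(cc1)S(=O)(=O)Cl
Why: Sulfonylation of the equatorial secondary alcohol under nucleophilic catalysis turns C1–O into a leaving group with retention at C1, and neither the enone nor the 1,1-disubstituted alkene reacts with TsCl.

Step 4
Reactants: 5 1β-tosyloxyeudesma-4(15),7(11)-dien-8-one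
Product: 7 1β-tosyloxy-15-noreudesm-7(11)-ene-4,8-dione (5α-H, 10β-CH3), via 4,15-diol 6 (not isolated)
Conditions: OsO4 (cat.), NaIO4, 2,6-lutidine, 1,4-dioxane–H2O, rt
Reagents that add atoms: osmium tetroxide, O=[Os](=O)(=O)=O (transfers the oxygen that stays on C4); sodium periodate, [Na+].[O-]I(=O)(=O)=O (reoxidises osmium and is the ultimate oxygen source)
Why: Lemieux–Johnson oxidation, in which OsO4 dihydroxylates the unhindered 1,1-disubstituted C4=C15 alkene far faster than the tetrasubstituted, electron-poor C7=C11 enone alkene and periodate cleaves the 4,15-diol 6 to the C4 ketone, 2,6-lutidine being too weak a base to enolise the γ-tosyloxy ketone.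

Step 5
Reactants: 7 1β-tosyloxy-15-noreudesm-7(11)-ene-4,8-dione
Product: 8 15-norlinden-7(11)-ene-4,8-dione (new C1–C3 bond on the α face; 1α-H, 3α-H, 5α-H, 10β-CH3; cyclopropane methylene C2 on the β face, syn to C14)
Conditions: LiN(SiMe3)2 (2.1 equiv), THF, −78 °C; DMPU, −78 → 0 °C; aq. NH4Cl at −78 °C
Reagents that add atoms: none
Why: Intramolecular enolate alkylation (3-exo-tet 1,3-elimination, as in the base-induced closure of 4-sulfonyloxycyclohexanones to bicyclo[3.1.0]hexan-2-ones), in which the amide base removes the unhindered C3 proton of the C4 ketone kinetically (C5 is a methine) and, with the second equivalent, a C9 proton of the enone, whose enolate is a bystander because the C9–C10 bond is gauche to C1–O; on warming, the α lobe of the C3 enolate displaces the equatorial 1β-tosylate from the rear, so that C1 is inverted, C3 is fixed by the necessarily cis ring fusion, and C2 comes to lie on the β face.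

Step 6
Reactants: 8 15-norlinden-7(11)-ene-4,8-dione; 9 methyltriphenylphosphonium bromide
Product: 10 lindena-4(15),7(11)-dien-8-one
Conditions: Ph3PCH3Br (2.5 equiv), KOt-Bu (2.2 equiv), THF, 0 °C → rt
Reagents that add atoms: methyltriphenylphosphonium bromide (9), C[P+](c1ccccc1)(c1ccccc1)c1ccccc1.[Br-]
Why: Wittig methylenation, in which the ylide adds to the saturated C4 carbonyl (the sabina ketone to sabinene type of olefination) in preference to the C8 carbonyl, which is cross-conjugated, flanked by a fully substituted alkene carbon and a neopentyl methylene and reversibly masked as its C9 enolate by the basic ylide, while the excess phosphonium salt buffers alkoxide so that H5 next to the C4 ketone is not epimerised before olefination.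

Step 7
Reactants: 10 lindena-4(15),7(11)-dien-8-one
Product: 11 lindenane ketone (11,12,13-trinorlinden-4(15)-en-8-one)
Conditions: KOH, H2O–EtOH, reflux, slow distillation of acetone
Reagents that add atoms: none
Why: Retro-aldol (retro-Claisen–Schmidt) cleavage, as in the hydrolysis of pulegone to 3-methylcyclohexanone, in which hydroxide adds to C11 of the enone, the β-hydroxy ketone fragments to acetone and the C7 enolate, and removal of acetone pulls the equilibrium over, with no stereocenter at risk because C7 and C9 are methylenes and C5 is no longer α to a carbonyl; the isopropylidene has by then served as a blocking group for C7/C8 through steps 3–6.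

Step 8
Reactants: 11 lindenane ketone (11,12,13-trinorlinden-4(15)-en-8-one); 12 ethyl pyruvate
Product: 13 ethyl 11-hydroxy-8-oxolinden-4(15)-en-12-oate (aldol adduct, mixture of isomers at C7 and C11)
Conditions: LiN(i-Pr)2, THF, −78 °C; ethyl pyruvate, −78 °C; aq. NH4Cl
Reagents that add atoms: ethyl pyruvate (12), CCOC(=O)C(C)=O
Why: Directed aldol addition, in which the amide base deprotonates the C8 ketone kinetically at C7 (C9 is neopentyl, next to the quaternary C10) and the lithium enolate adds to the ketone carbonyl of ethyl pyruvate, bringing in C11, C12 and C13; the two new stereocenters (C7, C11) are left uncontrolled because both become sp2 in step 9.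

Step 9
Reactants: 13 ethyl 11-hydroxy-8-oxolinden-4(15)-en-12-oate
Product: 15 chloranthalactone A (lindena-4(15),7(11),8-trien-12,8-olide; 1R,3S,5S,10S), via alkylidene keto ester 14 (not isolated)
Conditions: TsOH·H2O (cat.), toluene, reflux (Dean–Stark)
Reagents that add atoms: none
Why: Acid-catalysed dehydration of the tertiary β-hydroxy ketone to the tetrasubstituted C7=C11 alkene, whose (Z)-form 14 undergoes enol lactonisation of the ester onto the C8 enol (the usual passage from a cyclohexanone–pyruvate aldol to a γ-alkylidene butenolide), driven by azeotropic removal of water and ethanol and by the conjugation of the dienolide, with no stereocenter formed.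

Step 10
Reactants: 15 chloranthalactone A (two molecules)
Product: 16 target dimer (head-to-head, anti cyclobutane dimer through C8–C8′ and C9–C9′)
Conditions: hν (medium-pressure Hg lamp, Pyrex), degassed hexane, rt
Reagents that add atoms: none
Why: [2+2] Photocycloaddition (photodimerisation, known for γ-alkylidene butenolides of this type) of the enol-lactone C8=C9 alkene, in which the first bond joins the two C9 atoms so that both radicals sit on C8, stabilised by oxygen and the butenolide (head-to-head), each monomer reacts on its α face away from the C14 methyl on the neighbouring C10, and the anti arrangement about the cyclobutane follows from steric repulsion, so that one enantiomer of 15 gives the twofold-symmetric dimer and sets C8, C9, C8′ and C9′.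

**Compound list**
1 | germacrone, (1(10)E,4E)-germacra-1(10),4,7(11)-trien-8-one | C/C1=C\CC(=C(C)C)C(=O)C/C(C)=C/CC1 | starting material
2 | (1R,10R)-1,10-epoxygermacra-4,7(11)-dien-8-one (trans-epoxide) | C/C1=C\CC(=C(C)C)C(=O)C[C@@]2(C)O[C@@H]2CC1 | intermediate
3 | (1R,5S,10R)-1-hydroxyeudesma-4(15),7(11)-dien-8-one (1β-OH, 5α-H, 10β-CH3) | C=C1CC[C@@H](O)[C@@]2(C)[C@H]1CC(=C(C)C)C(=O)C2 | intermediate
4 | p-toluenesulfonyl chloride | Cc1ccc(cc1)S(=O)(=O)Cl | starting material
5 | 1β-tosyloxyeudesma-4(15),7(11)-dien-8-one | C=C1CC[C@@H](OS(=O)(=O)c3ccc(C)cc3)[C@@]2(C)[C@H]1CC(=C(C)C)C(=O)C2 | intermediate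
6 | 4,15-dihydroxy-1β-tosyloxyeudesm-7(11)-en-8-one (C4 configuration immaterial) | OCC1(O)CC[C@@H](OS(=O)(=O)c3ccc(C)cc3)[C@@]2(C)[C@H]1CC(=C(C)C)C(=O)C2 | intermediate (not isolated)
7 | 1β-tosyloxy-15-noreudesm-7(11)-ene-4,8-dione | O=C1CC[C@@H](OS(=O)(=O)c3ccc(C)cc3)[C@@]2(C)[C@H]1CC(=C(C)C)C(=O)C2 | intermediate
8 | 15-norlinden-7(11)-ene-4,8-dione (1α-H, 3α-H, 5α-H, 10β-CH3, C2 on the β face) | O=C1[C@H]2C[C@H]2[C@@]2(C)[C@H]1CC(=C(C)C)C(=O)C2 | intermediate
9 | methyltriphenylphosphonium bromide | C[P+](c1ccccc1)(c1ccccc1)c1ccccc1.[Br-] | starting material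
10 | lindena-4(15),7(11)-dien-8-one | C=C1[C@H]2C[C@H]2[C@@]2(C)[C@H]1CC(=C(C)C)C(=O)C2 | intermediate
11 | lindenane ketone, 11,12,13-trinorlinden-4(15)-en-8-one | C=C1[C@H]2C[C@H]2[C@@]2(C)[C@H]1CCC(=O)C2 | intermediate
12 | ethyl pyruvate | CCOC(=O)C(C)=O | starting material
13 | ethyl 11-hydroxy-8-oxolinden-4(15)-en-12-oate (mixture at C7 and C11) | C=C1[C@H]2C[C@H]2[C@@]2(C)[C@H]1CC(C(C)(O)C(=O)OCC)C(=O)C2 | intermediate
14 | ethyl (7(11)Z)-8-oxolindena-4(15),7(11)-dien-12-oate | C=C1[C@H]2C[C@H]2[C@@]2(C)[C@H]1C/C(=C(\C)C(=O)OCC)C(=O)C2 | intermediate (not isolated)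
15 | chloranthalactone A, lindena-4(15),7(11),8-trien-12,8-olide | C=C1[C@H]2C[C@H]2[C@@]2(C)[C@H]1CC1=C(C)C(=O)OC1=C2 | intermediate
16 | head-to-head anti [2+2] dimer of 15 (CNP0265879.1) | C=C1[C@H]2C[C@H]2[C@@]2(C)[C@H]1CC1=C(C)C(=O)O[C@]13[C@H]2[C@H]1[C@@]2(C)[C@@H]4C[C@@H]4C(=C)[C@@H]2CC2=C(C)C(=O)O[C@@]213 | target

**Step count:** 10 steps in total. Longest linear sequence: 10 steps (1 → 16; both halves of 16 come from the same intermediate 15).

**Steps most likely to fail**

Step 5. The risk is proton transfer between the C9 enolate of the enone and the C4 ketone while the mixture warms. This would move the C4 enolate from C3 to C5 (closure to the isomeric C1–C5 cyclopropane) or epimerise C5 of 8 to the cis-fused ketone. The fallback removes the second carbonyl from play before the closure. It sets out from 3: retro-aldol cleavage with aqueous KOH in refluxing ethanol should give 1β-hydroxy-11,12,13-trinoreudesm-4(15)-en-8-one F5, and ketalisation (ethylene glycol, PPTS, benzene, Dean–Stark) its 8,8-ethylenedioxy derivative F6. Tosylation as in step 3 gives the tosylate F7, and OsO4/NaIO4/2,6-lutidine cleaves C4=C15 through the 4,15-diol F8 to the 15-nor-4-ketone F9. LiN(SiMe3)2 (1.05 equiv, THF, −78 → 0 °C), acting on the only enolisable carbonyl, should close the cyclopropyl ketone ketal F10, and Wittig methylenation gives the 4(15)-methylene ketal F11. Mild deketalisation (PPTS, acetone–H2O) returns to the route at 11, so steps 6 and 7 are bypassed as well.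

Step 1. The risk is insufficient discrimination between the two trisubstituted ring alkenes and between the two enantiomeric ring conformers, with base-mediated isomerisation of the β,γ-unsaturated ketone in the pH 10.5 buffer as a further drain. The fallback replaces asymmetric catalysis by resolution. It sets out from 1: mCPBA (CH2Cl2, NaHCO3, 0 °C) gives racemic trans-1,10-epoxygermacra-4,7(11)-dien-8-one F1, which is separated from the 4,5-epoxide and cyclised with BF3·OEt2 exactly as in step 2 to racemic 1β-hydroxyeudesma-4(15),7(11)-dien-8-one F2. Esterification with (S)-O-methylmandelic acid (DCC, DMAP) gives two diastereomeric esters, the (S)-O-methylmandelate of 3 F3 and the (S)-O-methylmandelate of the enantiomeric alcohol F4, which are separated by chromatography. Saponification of F3 (LiOH, THF–H2O) returns to the route at 3.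

Step 7. The risk is that hydration of the hindered tetrasubstituted enone is too slow, so that under forcing conditions aldol self-condensation of 11 or migration of the C4=C15 alkene overtakes the cleavage. The fallback excises the isopropylidene oxidatively instead and builds the butenolide by olefination. It sets out from 8: ozonolysis of its only alkene (O3, CH2Cl2–MeOH, −78 °C; Me2S) gives 15-norlindane-4,7,8-trione F12 (the 7,8-dione largely enolised). Ethyl 2-(triphenylphosphoranylidene)propanoate (toluene, 80 °C) should olefinate the less hindered C7 carbonyl to ethyl (7(11)Z)-4,8-dioxo-15-norlinden-7(11)-en-12-oate F13, which on heating with catalytic TsOH lactonises onto the C8 enol to 4-oxo-15-norlindena-7(11),8-dien-12,8-olide F14. Takai–Lombardo methylenation (Zn, CH2Br2, TiCl4, THF–CH2Cl2), which is not basic and spares lactones, returns to the route at 15.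

**Further compounds**
F1 | step 1 | racemic trans-1,10-epoxygermacra-4,7(11)-dien-8-one (both enantiomers written) | C/C1=C\CC(=C(C)C)C(=O)C[C@@]2(C)O[C@@H]2CC1.C/C1=C\CC(=C(C)C)C(=O)C[C@]2(C)O[C@H]2CC1
F2 | step 1 | racemic 1β-hydroxyeudesma-4(15),7(11)-dien-8-one (both enantiomers written) | C=C1CC[C@@H](O)[C@@]2(C)[C@H]1CC(=C(C)C)C(=O)C2.C=C1CC[C@H](O)[C@]2(C)[C@@H]1CC(=C(C)C)C(=O)C2
F3 | step 1 | (S)-O-methylmandelate of 3 | C=C1CC[C@@H](OC(=O)[C@@H](OC)c3ccccc3)[C@@]2(C)[C@H]1CC(=C(C)C)C(=O)C2
F4 | step 1 | (S)-O-methylmandelate of the enantiomer of 3 | C=C1CC[C@H](OC(=O)[C@@H](OC)c3ccccc3)[C@]2(C)[C@@H]1CC(=C(C)C)C(=O)C2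
F5 | step 5 | 1β-hydroxy-11,12,13-trinoreudesm-4(15)-en-8-one | C=C1CC[C@@H](O)[C@@]2(C)[C@H]1CCC(=O)C2
F6 | step 5 | 8,8-ethylenedioxy-11,12,13-trinoreudesm-4(15)-en-1β-ol | C=C1CC[C@@H](O)[C@@]2(C)[C@H]1CCC1(OCCO1)C2
F7 | step 5 | 8,8-ethylenedioxy-1β-tosyloxy-11,12,13-trinoreudesm-4(15)-ene | C=C1CC[C@@H](OS(=O)(=O)c3ccc(C)cc3)[C@@]2(C)[C@H]1CCC1(OCCO1)C2
F8 | step 5 | 8,8-ethylenedioxy-1β-tosyloxy-11,12,13-trinoreudesmane-4,15-diol (not isolated) | OCC1(O)CC[C@@H](OS(=O)(=O)c3ccc(C)cc3)[C@@]2(C)[C@H]1CCC1(OCCO1)C2
F9 | step 5 | 8,8-ethylenedioxy-1β-tosyloxy-11,12,13,15-tetranoreudesman-4-one | O=C1CC[C@@H](OS(=O)(=O)c3ccc(C)cc3)[C@@]2(C)[C@H]1CCC1(OCCO1)C2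
F10 | step 5 | 8,8-ethylenedioxy-11,12,13,15-tetranorlindan-4-one | O=C1[C@H]2C[C@H]2[C@@]2(C)[C@H]1CCC1(OCCO1)C2
F11 | step 5 | 8,8-ethylenedioxy-11,12,13-trinorlinden-4(15)-ene | C=C1[C@H]2C[C@H]2[C@@]2(C)[C@H]1CCC1(OCCO1)C2
F12 | step 7 | 15-norlindane-4,7,8-trione (11,12,13-trinor) | O=C1[C@H]2C[C@H]2[C@@]2(C)[C@H]1CC(=O)C(=O)C2
F13 | step 7 | ethyl (7(11)Z)-4,8-dioxo-15-norlinden-7(11)-en-12-oate (not isolated) | O=C1[C@H]2C[C@H]2[C@@]2(C)[C@H]1C/C(=C(\C)C(=O)OCC)C(=O)C2
F14 | step 7 | 4-oxo-15-norlindena-7(11),8-dien-12,8-olide | O=C1[C@H]2C[C@H]2[C@@]2(C)[C@H]1CC1=C(C)C(=O)OC1=C2
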